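Q in the noon run, which is this very flask followed so far, reads 95 % of the E charged at 4.00 h. So over those first hours it has climbed by 15.7 mM h⁻¹ on average, and the knee lies somewhere inside that span. After the knee the line is level, between 93 % and 96 %, which is within the scatter.

| setting | noon | dawn | flask |
|---|---|---|---|
| E | 0.066 M | 0.099 M | 0.066 M |
| X | 0.0627 M | 0.0627 M | 0.0627 M |
| Z | 7.3 mM | 7.3 mM | 7.3 mM |
| remark | the very flask that is asked about, followed so far | run made earlier |  |
| time |  |  | 2.5 d |

- noon (time / h: Q / %, J / %): 4.00: 95, 5; 8.00: 93, 1; 10.0: 94, 4; 15.0: 96, 3; 20.0: 95, 4
- dawn (time / h: Q / %, J / %): 8.00: 64, 21; 15.0: 63, 21; 25.0: 62, 22; 30.0: 65, 22; 40.0: 64, 21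

(scatter of a reading: 1.5 percentage points)

* at 2.5 d, what has stopped the reaction, if anything has (X has run out first / no working catalyst is left / forward and back rates have come level / it is still moving / all of E has reacted)
* amount of Q at 2.5 d, in percent of the E charged
* amount of J at 2.5 d, in percent of the E charged

- the analysis behind the earlier runs scatters by 1.5 percentage points, standard deviation
- the reaction counts as stopped when no species that holds the E changes by six tenths of a point or more over the second half of the time

The dawn run has more E and the same X, and it levels at 62 % to 65 %. In molar terms the first readings of the two runs lie close together: 0.0627 M of Q at noon and 0.0634 M at dawn, against 0.0627 M of X charged. So I read one X per Q, with X as the limiting reagent, and I carry one number: the ceiling, [X] charged over [E] charged, as a percentage of the E charged. For this flask it is 95.0 %, and for the dawn run 63.3 %.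

The rest of the E stays outside Q. At dawn J reads 21 % of a rest of 36.7 %, a share of 57.3 %. Applied to this flask's rest of 5.00 %, that share gives me J at 2.86 %, with Q on the ceiling. The asked time is later than the first reading of the noon run, and the line of that run is already level.

The forecast says X has run out first, with Q at 94.8 % (93.5 % to 95.8 %) and J at 3.1 % (2.2 % to 4.2 %), which is slightly above my J. Its ground is that “one X is consumed per Q and X is limiting”.

At 2.5 d the flask's answer is that X has run out first, with Q at 95.0 %, J at 3.00 % and 0 % of the X charge left.

    E + Z ⇌ Z + J (K = 1.50, k = 0.470 L mol⁻¹ s⁻¹)
    X + Z + J → Z + Q (k = 5.60 L² mol⁻² s⁻¹)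

Q in this flask stands on the ceiling of 95.0 %, and Z is still at 100 %, so the catalyst is intact when the reaction stops. E still shows 2.00 % because J returns to E: in the run with that return taken away, conversion of E goes from 98.0 % to 100 %. The ceiling carries over to the neighbour flask with 0.11 M of E, where [X] charged over [E] charged is 57.0 %. That neighbour flask ends with Q at 57.0 %.

The runs are calculated for an exercise, noise included.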